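## The problem

Compound 17 is an achiral 6-hydroxy-3-pentylisocoumarin that carries a 2-hydroxy-4-methoxy-6-pentylphenyl group on O8. Ring A and the pyranone are fused, and ring B hangs from C8 through the ether oxygen. There is no stereocentre to set; any sp3 centre that appears on the way ends as an aromatic carbon, so no centre has to control another. The difficult bond is C8–O–C1′. The oxygen lies peri to the C1 carbonyl on ring A and between a hydroxyl (C2′) and a pentyl group (C6′) on ring B, so the ether is tri-ortho-substituted and joins a chelated, weakly nucleophilic phenol to an electron-rich arene. Ring B also needs its three oxygens (C1′, C2′, C4′) distinguished as aryl ether, free phenol and methyl ether. The enol lactone is opened by hydroxide or alkoxide, its C3=C4 bond can be saturated under hydrogenation, and the 1,2,4-trioxygenated ring B is easily over-oxidised, so the late steps must be mild, non-reductive and free of strong nucleophiles. The enabling feature is that C1, C8a, C8, C7, C6, C5, C4a, C4, C3 and the pentyl group form one unbranched fourteen-carbon chain with oxygen on every second carbon. This is a hexanoyl starter plus four acetate units, and it can be folded by one aldol bond (C8a–C4a) and one acyl transfer (O2–C1) with no change of oxidation level.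

## Retrosynthesis

**17 from 16.** The last cut is the methoxymethyl ether on O6. An acid-labile group is preferred to a benzyl ether because hydrogenolysis would put the C3=C4 bond at risk, while dilute acid in methanol leaves the lactone, the diaryl ether and the methyl ether alone. The forward step only has to cleave one acetal.

**16 from 15, and 15 from 10 and 14.** Ring B is taken back to a cyclohexenone, and the C1′–O bond is then cut as a bond between a phenoxide and an sp3 carbon. A direct aryl–oxygen coupling would have to join the chelated 8-hydroxyl of 10 to a di-ortho-substituted, electron-rich aryl halide, the least favourable case for copper- or palladium-mediated etherification. In 14 the same carbon is a secondary bromide activated by the adjacent carbonyl. That carbonyl later becomes the C2′ hydroxyl and the enol-ether oxygen becomes the C4′ methoxyl, so the three oxygens of ring B are differentiated from the outset. The forward reactions must achieve an SN2 displacement by a hindered phenoxide and then remove two hydrogens from 15 (C5′–C6′) without harming the rest.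

**14 from 12, and 12 from 11.** The C–Br bond is cut at the α′ position of the vinylogous ester, the site reached by kinetic deprotonation. Enol ether 12 comes from the symmetric dione 11, so only one regioisomer can form. Compounds 12 and 14 are far simpler than ring B itself, and the stereocentres of 14 need no control.

**10 from 9.** The 6-hydroxyl of 9 is the more acidic and is not hydrogen-bonded, so a single selective protection exposes O8 as the only nucleophile. This costs one step and avoids any selectivity question in the etherification.

**9 from 6 (key disconnection).** Both rings of the isocoumarin are opened at C8a–C4a and O2–C1, leading to the linear diketo-dioxinone 6. Building ring A from a preformed arene, for instance by side-chain metalation of an orsellinate, would need strong base, protecting groups and a separate lactonisation. Here the chain already holds every carbon and oxygen of 9 at the right oxidation level. The forward reaction must fold the chain in one sense only; masking the C3 ketone as a dioxolane leaves a single aldol mode open. After ring A has formed, the unmasked ketone is used to close the pyranone, through resorcylate 7 and ketone 8.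

**6 from 5 and 3.** The chain is cut between future C5 and C4a: the terminal carbon of the dianion of keto-dioxinone 5 is acylated by Weinreb amide 3. This joins two fragments of similar size, and the amide's stable tetrahedral adduct prevents over-addition. The ketal must survive, and it does under purely basic conditions.

**5 from 4, and 3 from 2 from 1.** Keto-dioxinone 5 results from C-acetylation of the dienolate of commercial dioxinone 4 (the future C7–C6 bond). Amide 3 comes from β-keto ester 1 by ketalisation to 2 and direct aminolysis. This avoids the free β-ketal acid and an activation step.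

## Roads not taken

**Alternative 1:** The cut is at C4a–C4 and C8a–C1, with the diaryl ether already present in an aryne precursor A1. Fluoride would generate the aryne from A1, and the anion of dimethyl malonate A2 would add at C4a, the carbon remote from the aryloxy group. The aryl anion at C8a would then attack an ester carbonyl and fragment to the homophthalate A3. The merits are real. The hindered ether is made early on simple partners, the oxygen substituent steers the regiochemistry, and aryne insertion into β-dicarbonyl C–C bonds is an established reaction type. The weak points are three. A1 is a 1,2,3,5-tetrasubstituted silyl triflate that needs a long regiocontrolled preparation. Malonates insert less cleanly than β-keto esters, with simple arylation competing. A3 still lacks C3 and the pentyl chain, so acylation, decarboxylation, lactonisation and two debenzylations follow, the last of these endangering C3=C4. On the ether bond this road is better than the chosen plan, which forms it late on a chelated phenol. The chosen plan sets against that a single fold delivering the whole isocoumarin at the correct oxidation level from cheap materials, and a shorter sequence.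

**Alternative 2:** Ring B is cut at C1′–C6′ and C2′–C3′. With a methoxide base the aryloxymalonate A4 would add to (E)-non-3-en-2-one A5, and the methyl ketone would then condense onto a malonate ester to close the cyclohexane-1,3-dione A6. The attraction is that the ether oxygen is attached to a malonate carbon before any hindrance exists and ring B is grown around it. This is at least as good an answer to the ether problem as step 9 of the chosen route. The weak points lie after A6. The quaternary β-keto ester must be decarboxylated without retro-Claisen or retro-Michael cleavage, and the dione must be aromatised. The resulting resorcinol must be mono-methylated at O4′ only. The aryl methyl group must then be converted into the 3-pentyl pyranone by side-chain metalation and acylation in the presence of all of ring B. The chosen plan gives up the easier ether formation. In return, the OH/OMe distinction of ring B is built in through enol ether 12, the pyranone arrives together with ring A, and the step count is clearly lower.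

**Alternative 3:** Ring A is cut at C6–C7, C8–C8a and C5–C6. Heating cyclobutenone A7 with aryl ethynyl ether A8 would give phenol A9 through vinylketene formation, (2+2) cycloaddition, ring opening and six-electron electrocyclisation. Its strength is that the ether oxygen enters as an ynol ether, so no hindered aryl–oxygen coupling is needed, and the pericyclic cascade fixes the substitution pattern of ring A. Its weaknesses are the multistep access to the 2,3-disubstituted A7, the fragility of the hindered A8, and a slow cascade for two encumbered partners. After A9 there is also a redox-heavy endgame: two desilylations, oxidation of both side chains, lactonisation, and debenzylation next to C3=C4. A7 and A9 also carry a stereocentre that serves no purpose. The chosen plan needs no oxidation-state changes on the isocoumarin half and no such centre. It pays for this with the late etherification.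

Key step: step 5

## Route

Remark: 17 is achiral. Compounds 12–15 are carried as racemates (14 and 15 as diastereomer mixtures), because both sp3 centres become aromatic carbons in step 10.

**Step 1**
Reactants: 1 ethyl 3-oxooctanoate
Product: 2 ethyl 2-(2-pentyl-1,3-dioxolan-2-yl)acetate
Conditions: ethylene glycol, TsOH·H2O (cat.), PhMe, reflux, Dean–Stark
Reagents that add atoms: ethylene glycol, OCCO
Why: Acid-catalysed ketalisation of the ketone of a β-keto ester with azeotropic removal of water; the ester is not affected.

**Step 2**
Reactants: 2 ethyl 2-(2-pentyl-1,3-dioxolan-2-yl)acetate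
Product: 3 N-methoxy-N-methyl-2-(2-pentyl-1,3-dioxolan-2-yl)acetamide
Conditions: MeNH(OMe)·HCl, iPrMgCl, THF, −20 → 0 °C
Reagents that add atoms: N,O-dimethylhydroxylamine hydrochloride, CNOC.Cl
Why: Direct aminolysis of the ester by the chloromagnesium amide (Weinreb amide formation); the ketal is stable to these basic conditions and the β-ketal acid is avoided.

**Step 3**
Reactants: 4 2,2,6-trimethyl-4H-1,3-dioxin-4-one
Product: 5 2,2-dimethyl-6-(2-oxopropyl)-4H-1,3-dioxin-4-one
Conditions: LiN(SiMe3)2 (2 equiv), THF, −78 °C; then AcCl
Reagents that add atoms: acetyl chloride, CC(=O)Cl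
Why: γ-Deprotonation gives the lithium dienolate, which is C-acylated at the exocyclic carbon (Claisen-type acylation); the second equivalent of base takes up the more acidic product.

**Step 4**
Reactants: 5 2,2-dimethyl-6-(2-oxopropyl)-4H-1,3-dioxin-4-one; 3 N-methoxy-N-methyl-2-(2-pentyl-1,3-dioxolan-2-yl)acetamide
Product: 6 2,2-dimethyl-6-[2,4-dioxo-5-(2-pentyl-1,3-dioxolan-2-yl)pentyl]-4H-1,3-dioxin-4-one
Conditions: 5 (2 equiv), LiN(iPr)2 (4 equiv), THF, −78 °C; then 3, −78 → −30 °C; aq. NH4Cl
Reagents that add atoms: none
Why: Crossed Claisen acylation of the keto-dioxinone dianion at its terminal, more reactive carbon by a Weinreb amide, whose chelated tetrahedral adduct prevents over-addition; 6 should be used promptly because it cyclises easily.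

**Step 5**
Reactants: 6 2,2-dimethyl-6-[2,4-dioxo-5-(2-pentyl-1,3-dioxolan-2-yl)pentyl]-4H-1,3-dioxin-4-one
Product: 9 6,8-dihydroxy-3-pentyl-1H-isochromen-1-one, via resorcylate acetonide 7 (not isolated), via ketone 8 (not isolated)
Conditions: Et3N, CH2Cl2, rt; then TFA, H2O, same flask, rt → 40 °C
Reagents that add atoms: water, O
Why: Et3N deprotonates the doubly activated CH2 between the dioxinone and the first ketone, and the extended enolate reacts through C5 of the dioxinone (future C8a) with the second ketone (future C4a) in a 6-(enolexo)-exo-trig aldol closure; loss of water and tautomerisation of the remaining ketone give resorcylate acetonide 7. This is the known base-mediated cycloaromatisation of diketo-dioxinones. Because the third ketone is held as a dioxolane, the competing six-membered aldol (the CH2 next to the dioxinone onto that ketone) cannot occur, so ring A can form in one way only. Wet TFA then hydrolyses the dioxolane to ketone 8, and the water released in the aromatisation already supplies the equivalent required. The enol oxygen of 8 attacks the protonated benzodioxinone carbonyl in a 6-exo-trig closure and the tetrahedral intermediate collapses with loss of acetone, which forms the pyranone and frees the chelated 8-hydroxyl; the closest known reaction types are the opening of benzodioxinones by internal oxygen nucleophiles and the acid-catalysed enol-lactonisation of 2-(2-oxoalkyl)benzoic acid derivatives to isocoumarins. Acid is chosen for this stage because in base the enolate on the pentyl side could attack C1 through carbon and give a naphthalene-1,3-diol, whereas under acid only attack through oxygen leads to a stable product. No stereocentre is formed.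

**Step 6**
Reactants: 9 6,8-dihydroxy-3-pentyl-1H-isochromen-1-one
Product: 10 8-hydroxy-6-(methoxymethoxy)-3-pentyl-1H-isochromen-1-one
Conditions: MeOCH2Cl (1.05 equiv), iPr2NEt, CH2Cl2, 0 °C
Reagents that add atoms: chloromethyl methyl ether, COCCl
Why: Selective O-alkylation of the more acidic, non-chelated 6-hydroxyl; the 8-hydroxyl is tied to the C1 carbonyl by a hydrogen bond and is far less reactive towards one equivalent of reagent.

**Step 7**
Reactants: 11 5-pentylcyclohexane-1,3-dione
Product: 12 3-methoxy-5-pentylcyclohex-2-en-1-one (racemic)
Conditions: MeOH, TsOH·H2O (cat.), 3 Å molecular sieves, reflux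
Reagents that add atoms: methanol, CO
Why: Acid-catalysed enol etherification of a cyclic 1,3-dione (vinylogous Fischer esterification); the dione is symmetric, so only one enol ether can form.

**Step 8**
Reactants: 12 3-methoxy-5-pentylcyclohex-2-en-1-one
Product: 14 6-bromo-3-methoxy-5-pentylcyclohex-2-en-1-one (racemic, mainly trans), via silyl dienol ether 13 (not isolated)
Conditions: LiN(iPr)2, THF, −78 °C; Me3SiCl; then NBS, THF, −78 → 0 °C
Reagents that add atoms: N-bromosuccinimide, O=C1CCC(=O)N1Br
Why: Kinetic deprotonation of a vinylogous ester occurs at the α′ carbon (Stork–Danheiser regiochemistry), and the cross-conjugated silyl dienol ether is brominated at that terminus. Attack anti to the pentyl group should favour the trans isomer, which is also the isomer that lacks an anti-periplanar H–C–C–Br arrangement for elimination.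

**Step 9**
Reactants: 10 8-hydroxy-6-(methoxymethoxy)-3-pentyl-1H-isochromen-1-one; 14 6-bromo-3-methoxy-5-pentylcyclohex-2-en-1-one
Product: 15 8-[(4-methoxy-2-oxo-6-pentylcyclohex-3-en-1-yl)oxy]-6-(methoxymethoxy)-3-pentyl-1H-isochromen-1-one (racemic diastereomer mixture)
Conditions: Cs2CO3, DMF, rt → 45 °C, 14 in excess
Reagents that add atoms: none
Why: Williamson-type SN2 displacement of an α-bromo ketone by the caesium phenoxide; the adjacent carbonyl accelerates substitution, and O8 is the only acidic site of 10. The configuration of the two new sp3 centres is irrelevant.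

**Step 10**
Reactants: 15 8-[(4-methoxy-2-oxo-6-pentylcyclohex-3-en-1-yl)oxy]-6-(methoxymethoxy)-3-pentyl-1H-isochromen-1-one
Product: 16 8-(2-hydroxy-4-methoxy-6-pentylphenoxy)-6-(methoxymethoxy)-3-pentyl-1H-isochromen-1-one
Conditions: DDQ (1.3 equiv), anhydrous 1,4-dioxane, 80 °C
Reagents that add atoms: none
Why: DDQ dehydrogenation of a cyclohexenone to a phenol: enolisation towards the aryloxy-bearing carbon, hydride abstraction from the pentyl-bearing carbon, and tautomerisation of the resulting dienone. The enol ether becomes the aryl methyl ether and the ketone the free 2′-hydroxyl, and anhydrous neutral conditions keep the enol ether from hydrolysing first.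

**Step 11**
Reactants: 16 8-(2-hydroxy-4-methoxy-6-pentylphenoxy)-6-(methoxymethoxy)-3-pentyl-1H-isochromen-1-one
Product: 17 6-hydroxy-8-(2-hydroxy-4-methoxy-6-pentylphenoxy)-3-pentyl-1H-isochromen-1-one
Conditions: HCl (2 M in MeOH), rt → 40 °C
Reagents that add atoms: none
Why: Acid-catalysed acetal exchange removes the methoxymethyl group. Methanol traps the methoxymethyl cation as dimethoxymethane, so it cannot alkylate the electron-rich ring B, and the lactone, diaryl ether and methyl ether are stable.

## Compound list

1 | ethyl 3-oxooctanoate | CCCCCC(=O)CC(=O)OCC | starting material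
2 | ethyl 2-(2-pentyl-1,3-dioxolan-2-yl)acetate | CCCCCC1(CC(=O)OCC)OCCO1 | intermediate
3 | N-methoxy-N-methyl-2-(2-pentyl-1,3-dioxolan-2-yl)acetamide | CCCCCC1(CC(=O)N(C)OC)OCCO1 | intermediate
4 | 2,2,6-trimethyl-4H-1,3-dioxin-4-one | CC1=CC(=O)OC(C)(C)O1 | starting material
5 | 2,2-dimethyl-6-(2-oxopropyl)-4H-1,3-dioxin-4-one | CC(=O)CC1=CC(=O)OC(C)(C)O1 | intermediate
6 | 2,2-dimethyl-6-[2,4-dioxo-5-(2-pentyl-1,3-dioxolan-2-yl)pentyl]-4H-1,3-dioxin-4-one | CCCCCC1(CC(=O)CC(=O)CC2=CC(=O)OC(C)(C)O2)OCCO1 | intermediate
7 | 7-hydroxy-2,2-dimethyl-5-[(2-pentyl-1,3-dioxolan-2-yl)methyl]-4H-1,3-benzodioxin-4-one (not isolated) | CCCCCC1(Cc2cc(O)cc3OC(C)(C)OC(=O)c23)OCCO1 | intermediate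
8 | 7-hydroxy-2,2-dimethyl-5-(2-oxoheptyl)-4H-1,3-benzodioxin-4-one (not isolated) | CCCCCC(=O)Cc1cc(O)cc2OC(C)(C)OC(=O)c12 | intermediate
9 | 6,8-dihydroxy-3-pentyl-1H-isochromen-1-one | CCCCCc1cc2cc(O)cc(O)c2c(=O)o1 | intermediate
10 | 8-hydroxy-6-(methoxymethoxy)-3-pentyl-1H-isochromen-1-one | CCCCCc1cc2cc(OCOC)cc(O)c2c(=O)o1 | intermediate
11 | 5-pentylcyclohexane-1,3-dione | CCCCCC1CC(=O)CC(=O)C1 | starting material
12 | 3-methoxy-5-pentylcyclohex-2-en-1-one (racemic) | CCCCCC1CC(=O)C=C(OC)C1 | intermediate
13 | 1-methoxy-5-pentyl-3-(trimethylsilyloxy)cyclohexa-1,3-diene (racemic, not isolated) | CCCCCC1CC(OC)=CC(O[Si](C)(C)C)=C1 | intermediate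
14 | 6-bromo-3-methoxy-5-pentylcyclohex-2-en-1-one (racemic, trans/cis mixture, configuration not specified) | CCCCCC1CC(OC)=CC(=O)C1Br | intermediate
15 | 8-[(4-methoxy-2-oxo-6-pentylcyclohex-3-en-1-yl)oxy]-6-(methoxymethoxy)-3-pentyl-1H-isochromen-1-one (racemic diastereomer mixture, configuration not specified) | CCCCCc1cc2cc(OCOC)cc(OC3C(=O)C=C(OC)CC3CCCCC)c2c(=O)o1 | intermediate
16 | 8-(2-hydroxy-4-methoxy-6-pentylphenoxy)-6-(methoxymethoxy)-3-pentyl-1H-isochromen-1-one | CCCCCc1cc2cc(OCOC)cc(Oc3c(O)cc(OC)cc3CCCCC)c2c(=O)o1 | intermediate
17 | 6-hydroxy-8-(2-hydroxy-4-methoxy-6-pentylphenoxy)-3-pentyl-1H-isochromen-1-one | CCCCCc1cc2cc(O)cc(Oc3c(O)cc(OC)cc3CCCCC)c2c(=O)o1 | target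

## Step count and risks

Total: 11 steps. Longest linear sequence: 8 steps (1, 2, 4, 5, 6, 9, 10, 11).

**Step 5 (key step).** The cycloaromatisation is expected to be reliable. The doubtful part is the second stage: after the ketal has been hydrolysed, acyl transfer from the benzodioxinone to the enol oxygen may stall. That carbonyl is only moderately activated under TFA, so the sequence could stop at the ketone or drift to the hydrolysed keto acid and its lactol. Premature loss of the dioxolane before ring A has closed would also open the competing fold. Fallback: the reaction is stopped after the Et3N stage and 7 is isolated. Opening of the benzodioxinone with NaOMe in MeOH should give methyl 2,4-dihydroxy-6-[(2-pentyl-1,3-dioxolan-2-yl)methyl]benzoate F1. Aqueous HCl in THF should unmask methyl 2,4-dihydroxy-6-(2-oxoheptyl)benzoate F2. TsOH in refluxing toluene should then close the keto ester to the isocoumarin with loss of methanol, returning to the route at 9.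

**Step 9.** Substitution by a chelated, peri-hindered phenoxide at a secondary, β-branched bromide may be slow. Base-induced dehydrobromination of 14 (mainly of its cis isomer), followed by tautomerisation to a phenol, could then consume the electrophile, as could addition–elimination at the enol-ether carbon. Fallback: the bond is made instead by palladium-catalysed aryl–oxygen coupling with reversed roles.
- From 14, DDQ in dioxane should give 2-bromo-5-methoxy-3-pentylphenol F3.
- MeOCH2Cl and iPr2NEt convert it into 2-bromo-5-methoxy-1-(methoxymethoxy)-3-pentylbenzene F4.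
- Hydroxylation with Pd2(dba)3, tBuXPhos and KOH in dioxane–water gives 4-methoxy-2-(methoxymethoxy)-6-pentylphenol F5.
- Separately, 10 is converted with Tf2O and pyridine into 6-(methoxymethoxy)-1-oxo-3-pentyl-1H-isochromen-8-yl trifluoromethanesulfonate F6.
- Coupling of F5 with the electron-poor triflate F6 (Pd(OAc)2, tBuXPhos, K3PO4, toluene, 100 °C) should give 8-[4-methoxy-2-(methoxymethoxy)-6-pentylphenoxy]-6-(methoxymethoxy)-3-pentyl-1H-isochromen-1-one F7.
- The conditions of step 11 remove both acetals and return to the route at 17.

**Step 10.** Dehydrogenation may be incomplete, because the vinylogous ester enolises reluctantly towards the aryloxy-bearing carbon. DDQ may also over-oxidise the electron-rich ring B once it has formed, and traces of water and acid could hydrolyse the enol ether before aromatisation and so erase the OH/OMe distinction. Fallback: a Saegusa–Ito sequence from 15. LiN(SiMe3)2 and Me3SiCl in THF at −78 °C should give 8-{[4-methoxy-6-pentyl-2-(trimethylsilyloxy)cyclohexa-1,3-dien-1-yl]oxy}-6-(methoxymethoxy)-3-pentyl-1H-isochromen-1-one F8. Pd(OAc)2 in MeCN should then effect β-hydride elimination from the divalent palladium enolate and tautomerisation of the dienone, returning to the route at 16.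

**Step 4.** Proton transfer from the acidic product to the dianion may limit conversion. Enolisation of the amide next to the ketal may lead to β-elimination and opening of the dioxolane, and 6 may cyclise during work-up or chromatography. Fallback: an aldol–oxidation sequence from 2. iBu2AlH in CH2Cl2 at −78 °C should give 2-(2-pentyl-1,3-dioxolan-2-yl)acetaldehyde F9. Addition of the dianion of 5 (LiN(iPr)2, THF, −78 °C) should give racemic 6-[4-hydroxy-2-oxo-5-(2-pentyl-1,3-dioxolan-2-yl)pentyl]-2,2-dimethyl-4H-1,3-dioxin-4-one F10. Dess–Martin periodinane oxidises this to the diketone, returning to the route at 6.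

## Further compounds

F1 | step 5 | methyl 2,4-dihydroxy-6-[(2-pentyl-1,3-dioxolan-2-yl)methyl]benzoate | CCCCCC1(Cc2cc(O)cc(O)c2C(=O)OC)OCCO1
F2 | step 5 | methyl 2,4-dihydroxy-6-(2-oxoheptyl)benzoate | CCCCCC(=O)Cc1cc(O)cc(O)c1C(=O)OC
F3 | step 9 | 2-bromo-5-methoxy-3-pentylphenol | CCCCCc1cc(OC)cc(O)c1Br
F4 | step 9 | 2-bromo-5-methoxy-1-(methoxymethoxy)-3-pentylbenzene | CCCCCc1cc(OC)cc(OCOC)c1Br
F5 | step 9 | 4-methoxy-2-(methoxymethoxy)-6-pentylphenol | CCCCCc1cc(OC)cc(OCOC)c1O
F6 | step 9 | 6-(methoxymethoxy)-1-oxo-3-pentyl-1H-isochromen-8-yl trifluoromethanesulfonate | CCCCCc1cc2cc(OCOC)cc(OS(=O)(=O)C(F)(F)F)c2c(=O)o1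
F7 | step 9 | 8-[4-methoxy-2-(methoxymethoxy)-6-pentylphenoxy]-6-(methoxymethoxy)-3-pentyl-1H-isochromen-1-one | CCCCCc1cc2cc(OCOC)cc(Oc3c(OCOC)cc(OC)cc3CCCCC)c2c(=O)o1
F8 | step 10 | 8-{[4-methoxy-6-pentyl-2-(trimethylsilyloxy)cyclohexa-1,3-dien-1-yl]oxy}-6-(methoxymethoxy)-3-pentyl-1H-isochromen-1-one (racemic) | CCCCCc1cc2cc(OCOC)cc(OC3=C(O[Si](C)(C)C)C=C(OC)CC3CCCCC)c2c(=O)o1
F9 | step 4 | 2-(2-pentyl-1,3-dioxolan-2-yl)acetaldehyde | CCCCCC1(CC=O)OCCO1
F10 | step 4 | 6-[4-hydroxy-2-oxo-5-(2-pentyl-1,3-dioxolan-2-yl)pentyl]-2,2-dimethyl-4H-1,3-dioxin-4-one (racemic) | CCCCCC1(CC(O)CC(=O)CC2=CC(=O)OC(C)(C)O2)OCCO1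
A1 | alternative 1 | 5-(benzyloxy)-3-[2-(benzyloxy)-4-methoxy-6-pentylphenoxy]-2-(trimethylsilyl)phenyl trifluoromethanesulfonate | CCCCCc1cc(OC)cc(OCc2ccccc2)c1Oc1cc(OCc2ccccc2)cc(OS(=O)(=O)C(F)(F)F)c1[Si](C)(C)C
A2 | alternative 1 | dimethyl malonate | COC(=O)CC(=O)OC
A3 | alternative 1 | methyl 4-(benzyloxy)-2-[2-(benzyloxy)-4-methoxy-6-pentylphenoxy]-6-(2-methoxy-2-oxoethyl)benzoate | CCCCCc1cc(OC)cc(OCc2ccccc2)c1Oc1cc(OCc2ccccc2)cc(CC(=O)OC)c1C(=O)OC
A4 | alternative 2 | dimethyl 2-[5-(benzyloxy)-2-(methoxycarbonyl)-3-methylphenoxy]propanedioate | COC(=O)C(Oc1cc(OCc2ccccc2)cc(C)c1C(=O)OC)C(=O)OC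
A5 | alternative 2 | (E)-non-3-en-2-one | CCCCC/C=C/C(C)=O
A6 | alternative 2 | methyl 1-[5-(benzyloxy)-2-(methoxycarbonyl)-3-methylphenoxy]-2,4-dioxo-6-pentylcyclohexane-1-carboxylate (diastereomer mixture) | CCCCCC1CC(=O)CC(=O)C1(Oc1cc(OCc2ccccc2)cc(C)c1C(=O)OC)C(=O)OC
A7 | alternative 3 | 2-[(tert-butyldimethylsilyloxy)methyl]-3-[2-(tert-butyldimethylsilyloxy)heptyl]cyclobut-2-en-1-one (racemic) | CCCCCC(CC1=C(CO[Si](C)(C)C(C)(C)C)C(=O)C1)O[Si](C)(C)C(C)(C)C
A8 | alternative 3 | 1-(benzyloxy)-2-(ethynyloxy)-5-methoxy-3-pentylbenzene | CCCCCc1cc(OC)cc(OCc2ccccc2)c1OC#C
A9 | alternative 3 | 3-[2-(benzyloxy)-4-methoxy-6-pentylphenoxy]-4-[(tert-butyldimethylsilyloxy)methyl]-5-[2-(tert-butyldimethylsilyloxy)heptyl]phenol (racemic) | CCCCCC(Cc1cc(O)cc(Oc2c(OCc3ccccc3)cc(OC)cc2CCCCC)c1CO[Si](C)(C)C(C)(C)C)O[Si](C)(C)C(C)(C)C
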